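At early times the oak flask gives me the number I carry. Over its first 3 readings, target outnumbers other capture product by 4.24 to one. I call this the opening odds: target formed per other capture product while both nucleophiles stand near their full charge. It is the selectivity factor, 2.12 as read, times the charge ratio 2.00.

| flask | starting material | first nucleophile | second nucleophile | remark | time |
|---|---|---|---|---|---|
| oak | 0.10 M | 0.10 M | 0.050 M | run made earlier |  |
| maple | 0.14 M | 0.10 M | 0.050 M | run made earlier |  |
| birch | 0.22 M | 0.10 M | 0.050 M | run made earlier |  |
| Thursday's | 0.10 M | 0.100 M | 0.0500 M | one stirred flow tank at steady state, fed with the mixture as stated, mean residence time 15 h |  |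
| Friday's | 0.10 M | 0.100 M | 0.0500 M | everything together in a closed stirred flask, run for 15 h | 15 h |
| Tuesday's | 0.10 M | 0.100 M | 0.0500 M | one stirred flow tank at steady state, fed with the mixture as stated, mean residence time 45.0 h |  |
| Monday's | 0.10 M | 0.100 M | 0.0500 M (fed, over 12.0 h) | all but second nucleophile at the start; second nucleophile goes in evenly over 12.0 h, the run ends at 15 h | 15 h |

| run | time / h | target / % | other capture product / % |
|---|---|---|---|
| oak | 1.33 | 6.4 | 1.6 |
| oak | 2.50 | 11.3 | 2.7 |
| oak | 4.00 | 15.8 | 3.6 |
| oak | 8.00 | 29.9 | 8.0 |
| oak | 15.0 | 45.0 | 13.7 |
| maple | 1.33 | 6.1 | 0 |
| maple | 2.50 | 11.6 | 3.3 |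
| maple | 4.00 | 16.6 | 3.9 |
| maple | 8.00 | 29.0 | 8.6 |
| maple | 15.0 | 43.3 | 14.6 |
| birch | 3.00 | 12.1 | 3.9 |
| birch | 6.00 | 23.9 | 7.6 |
| birch | 10.0 | 31.8 | 11.2 |
| birch | 12.0 | 36.7 | 13.9 |
| birch | 15.0 | 41.1 | 18.2 |

(standard deviation of a reading: 0.5 percentage points)

- the stated concentrations are those of everything mixed, before any reaction; amounts are the same in each set-up
- the feed brings no volume worth counting
- the earlier runs were made in a closed, stirred flask
- a reading or a percentage of target counts all its forms, free or not

1. the set-up with the highest share of target in all that became target or other capture product, at the outlet or at the end ("none" if the first two lie within 2 percentage points) (Thursday's / Friday's / Tuesday's / Monday's / none)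
2. share of target in all that became target or other capture product, at the outlet or at the end, Thursday's
3. share of target in all that became target or other capture product, at the outlet or at the end, Friday's
4. share of target in all that became target or other capture product, at the outlet or at the end, Tuesday's
5. share of target in all that became target or other capture product, at the outlet or at the end, Monday's

The second nucleophile is charged in the smaller amount. Let y be the fraction of its charge left and x the same for the first nucleophile, each product taking one of its nucleophile. The odds at any moment are then the opening odds times x/y. Is one number enough? In a closed flask the two balances divide to give the selectivity factor as ln x / ln y. Oak's last reading gives 1.87 and birch's 1.45, both lower than the opening reading . So it is not quite enough, and I trust it best near the start.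

Still, I commit to the ranking. Friday's repeats oak's recipe, whose last reading has a share of 76.7 %. Monday's starts with y at zero, so I put it first, above the opening share 80.9 %.

The forecast, “which the two nucleophiles then share”, names Monday's, with 75.2 %, 76.3 %, 73.4 % and 84.3 % in the order asked.

The flask gives Monday's, with 75.1 %, 76.7 %, 72.4 % and 84.3 %.

    second nucleophile + intermediate → other capture product (k = 0.125 /M/s)
    starting material → intermediate (k = 1.65 × 10⁻⁵ /s)
    first nucleophile + intermediate → target (k = 0.258 /M/s)
    first nucleophile + target ⇌ idle adduct, settled at all times (K = 5.70 /M)

Thursday's tank holds x at 0.561 and y at 0.766, so the opening odds predict a share of 75.6 % against the simulated 75.1 %. Monday's flask is not at rest at 15 h: target, idle adduct counted in, stands at 49.7 % and other capture product at 9.24 %, leaving 41.1 % of the charge in neither. After 150 h Monday's share is 75.6 %, within 2 percentage points of Friday's 76.7 %.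

All runs were generated by integration with constants of no real substance; scatter was added.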